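**Retrosynthetic overview**

1. Target 10 ← catalyst-controlled epoxidation of oxocene 9 ← ring-closing metathesis of diene 8 (O-allyl ether at C8 plus an isopropenyl group made from the C13 methyl ketone) ← bromo ketol 6.
2. 6 ← one cationic (3+3) annulation/bicyclisation of two achiral pieces: allylic alcohol 2 (from geranylacetone; supplies C1 and C5–C13) and vinyl bromide 4 (supplies C2–C3–C4 with both C4 methyls). New bonds: C1–C2, C4–C5, C9–C10 and C8–O.
3. Enabling feature: in ring A the bromine sits on C3, between the C2 methylene and the gem-dimethyl carbon C4. A 2-bromo-3-methylbut-1-ene unit can therefore react as a nucleophile at C2 and, after a hydride shift that leaves a C3/C4 bromonium ion, as an electrophile at C4. The C5=C10 and C8=C9 olefins and the C13 ketone oxygen then relay the cation to C8.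
4. Order of ring formation: ring A, ring B and a transient dihydropyran in step 3; the oxocane in step 6; the oxirane in step 7.

Key step: step 3

Remark: positions are given in labdane numbering (ring A = C1–C5 and C10, ring B = C5–C10, oxocane = O, C8, C9, C11–C15, methyl groups = C16–C20); the target is (3R,5S,8S,9S,10R,13S,14R). Compound 4 is made in step 2 in case it cannot be bought.

**Route**

Step 1
Reactants: 1 (E)-geranylacetone, (5E)-6,10-dimethylundeca-5,9-dien-2-one
Product: 2 (5E,9E)-11-hydroxy-6,10-dimethylundeca-5,9-dien-2-one
Conditions: SeO2 (cat.), t-BuOOH, salicylic acid (cat.), CH2Cl2, 0 °C to rt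
Reagents that add atoms: tert-butyl hydroperoxide, CC(C)(C)OO (oxygen carried by catalytic SeO2, O=[Se]=O)
Why: Catalytic SeO2 allylic oxidation (ene reaction followed by a [2,3]-sigmatropic shift) should attack the terminal trisubstituted olefin at its E methyl group, giving the E allylic alcohol and leaving the inner olefin and the ketone untouched.

Step 2
Reactants: 3 3-methylbut-1-yne
Product: 4 2-bromo-3-methylbut-1-ene
Conditions: Et4N·HBr2, CH2Cl2, 40 °C (sealed vessel)
Reagents that add atoms: tetraethylammonium hydrogen dibromide, CC[N+](CC)(CC)CC.Br.[Br-]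
Why: Markovnikov hydrobromination of a terminal alkyne with a hydrogen dibromide salt should stop at the 2-bromoalkene, because the vinyl bromide formed is much less reactive than the alkyne.

Step 3
Reactants: 2 (5E,9E)-11-hydroxy-6,10-dimethylundeca-5,9-dien-2-one; 4 2-bromo-3-methylbut-1-ene
Product: 6 bromo ketol (3R,5S,8S,9S,10R)-3-bromo-8-hydroxy-14,15-dinorlabdan-13-one, via tricyclic bromo enol ether 5 (not isolated)
Conditions: 4 (large excess, used as cosolvent), confined chiral imidodiphosphorimidate Brønsted acid built from two 3,3'-diaryl-1,1'-bi-2-naphthol units with N-trifluoromethylsulfonyl groups (cat., the antipode that leads to the 3R series), (CF3)2CHOH/CH2Cl2, −40 °C, slow addition of 2; then 1 M HCl, THF, rt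
Reagents that add atoms: water, O
Why: Proposed new method: the acid ionises allylic alcohol 2 to its 2-methylallyl cation, whose primary terminus is attacked by the CH2 end of vinyl bromide 4 (C1–C2); the bromine-stabilised cation at C3 then undergoes a 1,2-hydride shift from the isopropyl CH to give the tertiary C4 cation bridged by bromine, and this bromonium ion is opened at C4 by the C5=C10 olefin (C4–C5), followed by C8=C9 and the ketone oxygen. The closest known reaction types are the capture of carbocations by 2-haloalkenes (Lansbury-type haloalkene annulation) and the bromonium-induced polyene cyclisation ending on a ketone, which passes through the same bromonium ion when it is generated from a bromine electrophile. Ring A closes 6-endo through a chair transition state, ring B closes 6-endo onto the C10 cation, and the transient dihydropyran closes by attack of the carbonyl oxygen on the C8 cation before aqueous acid opens the enol ether 5 to the ketol. C3 should carry bromine equatorial because the bromonium ion is opened anti within the chair, C5 and C10 become trans by anti addition across the E olefin, C9 and C8 follow from the E C8=C9 olefin and anti attack of oxygen, and the absolute sense is to be imposed by the confined chiral counter-anion paired with the cations. The step needs the allyl cation to be taken by 4 at C1 and not by a second molecule of 2, which the large excess of 4 and slow addition of 2 should secure, helped by the fact that ring closure of the olefins of 2 onto their own allyl cation would be anti-Markovnikov; it also needs the hydride shift to outrun proton loss, and a proton lost this way gives a vinyl bromide that the acid should return to the same cations.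

Step 4
Reactants: 6 bromo ketol (3R,5S,8S,9S,10R)-3-bromo-8-hydroxy-14,15-dinorlabdan-13-one
Product: 7 (3R,5S,8S,9S,10R)-3-bromo-15-norlabd-13-en-8-ol (C9 side chain CH2CH2C(CH3)=CH2)
Conditions: Ph3PCH3Br, KOtBu, THF, 0 °C to rt; acid-free work-up
Reagents that add atoms: methyltriphenylphosphonium bromide, C[P+](c1ccccc1)(c1ccccc1)c1ccccc1.[Br-]
Why: Wittig methylenation of the methyl ketone should proceed without touching the equatorial neopentyl bromide, which has no anti-periplanar hydrogen and is shielded from backside attack.

Step 5
Reactants: 7 (3R,5S,8S,9S,10R)-3-bromo-15-norlabd-13-en-8-ol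
Product: 8 (3R,5S,8S,9S,10R)-8-allyloxy-3-bromo-15-norlabd-13-ene
Conditions: KH, allyl bromide, 18-crown-6 (cat.), THF, 0 °C to rt
Reagents that add atoms: allyl bromide, C=CCBr
Why: Williamson etherification of the tertiary potassium alkoxide with a reactive allylic bromide should give the allyl ether without touching any stereocentre.

Step 6
Reactants: 8 (3R,5S,8S,9S,10R)-8-allyloxy-3-bromo-15-norlabd-13-ene
Product: 9 oxocene (3R,5S,8S,9S,10R,13Z)-3-bromo-8,15-epoxylabd-13-ene
Conditions: second-generation Hoveyda–Grubbs catalyst RuCl2(H2IMes)(=CH-C6H4-2-OiPr) (cat.), 1,4-benzoquinone (cat.), toluene (high dilution), 80 °C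
Reagents that add atoms: none
Why: Ring-closing metathesis should start at the allyl ether and close onto the 1,1-disubstituted olefin to give the trisubstituted Z olefin, the only geometry an eight-membered ring allows, helped by the trans-diequatorial ring fusion that holds the two chains gauche.

Step 7
Reactants: 9 oxocene (3R,5S,8S,9S,10R,13Z)-3-bromo-8,15-epoxylabd-13-ene
Product: 10 target (3R,5S,8S,9S,10R,13S,14R)-3-bromo-8,15:13,14-diepoxylabdane
Conditions: 1,2:4,5-di-O-isopropylidene-β-D-erythro-hexo-2,3-diulo-2,6-pyranose (D-fructose-derived ketone, cat.), 2KHSO5·KHSO4·K2SO4, K2CO3, Bu4NHSO4, MeCN/CH2(OMe)2/aq. Na2B4O7 buffer, 0 °C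
Reagents that add atoms: potassium peroxymonosulfate KHSO5, [K+].[O-]S(=O)(=O)OO
Why: Shi epoxidation, in which the spiro transition state of the dioxirane from this ketone on a trisubstituted olefin should deliver oxygen to the face that gives 13S,14R; being catalyst-controlled, it should also turn any residual wrong antipode into a separable diastereomer.

**Compound list**

1 | (E)-geranylacetone, (5E)-6,10-dimethylundeca-5,9-dien-2-one | CC(=O)CC/C=C(\C)CCC=C(C)C | starting material
2 | (5E,9E)-11-hydroxy-6,10-dimethylundeca-5,9-dien-2-one | CC(=O)CC/C=C(\C)CC/C=C(\C)CO | intermediate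
3 | 3-methylbut-1-yne | CC(C)C#C | starting material
4 | 2-bromo-3-methylbut-1-ene | CC(C)C(Br)=C | intermediate
5 | tricyclic bromo enol ether, (3R,5S,8S,9S,10R)-3-bromo-8,13-epoxy-14,15-dinorlabd-12-ene (trans-decalin, equatorial Br, dihydropyran fused at C8–C9) | CC1(C)[C@H](Br)CC[C@]2(C)[C@@H]1CC[C@]1(C)OC(C)=CC[C@@H]21 | intermediate
6 | bromo ketol, (3R,5S,8S,9S,10R)-3-bromo-8-hydroxy-14,15-dinorlabdan-13-one (trans-decalin, equatorial Br cis to the C10 methyl, axial C8 methyl, equatorial C8–OH, equatorial 3-oxobutyl chain at C9) | CC1(C)[C@H](Br)CC[C@]2(C)[C@@H]1CC[C@](C)(O)[C@H]2CCC(C)=O | intermediate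
7 | (3R,5S,8S,9S,10R)-3-bromo-15-norlabd-13-en-8-ol | CC1(C)[C@H](Br)CC[C@]2(C)[C@@H]1CC[C@](C)(O)[C@H]2CCC(C)=C | intermediate
8 | (3R,5S,8S,9S,10R)-8-allyloxy-3-bromo-15-norlabd-13-ene | CC1(C)[C@H](Br)CC[C@]2(C)[C@@H]1CC[C@](C)(OCC=C)[C@H]2CCC(C)=C | intermediate
9 | oxocene, (3R,5S,8S,9S,10R,13Z)-3-bromo-8,15-epoxylabd-13-ene | CC1(C)[C@H](Br)CC[C@]2(C)[C@@H]1CC[C@]1(C)OC/C=C(C)\CC[C@@H]21 | intermediate
10 | (3R,5S,8S,9S,10R,13S,14R)-3-bromo-8,15:13,14-diepoxylabdane (CNP0311742.1) | CC1(C)[C@H](Br)CC[C@]2(C)[C@@H]1CC[C@]1(C)OC[C@H]3O[C@@]3(C)CC[C@@H]21 | target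

**Step count**

Total steps: 7. Longest linear sequence: 6 steps (1 → 2 → 6 → 7 → 8 → 9 → 10; step 2 is a one-step branch).

**Steps most likely to fail**

1. Step 3 (proposed new method). What may go wrong: the allyl cation is consumed by a second molecule of 2 or by the solvent faster than by the weakly nucleophilic vinyl bromide; the C3 cation loses a proton instead of undergoing the hydride shift; the counter-anion induces too little asymmetry. The fallback uses known chemistry: the linear polyene is made first, bromine is brought in as an electrophile and the antipodes are separated. It sets out from 1 and comes back at 6. Addition of CH2=CHMgBr to 1 in THF should give (6E)-nerolidol F1. Heating F1 with methyl acetoacetate and Al(OiPr)3 should give nerolidyl acetoacetate F2, which undergoes the Carroll rearrangement in the same flask to (5E,9E)-farnesylacetone F3 and (5Z,9E)-farnesylacetone F4; F4 is removed on AgNO3-impregnated silica. F3 is cyclised with Et2SBr·SbBrCl5 in MeNO2 at −25 °C (bromonium-induced polyene cyclisation ending on the ketone) to the racemic enol ether, that is 5 and the mirror-image enol ether F5. Hydrolysis with 1 M HCl in THF should give 6 and the mirror-image ketol F6, and preparative chromatography on a chiral stationary phase removes F6.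

2. Step 6. What may go wrong: intermolecular metathesis and migration of the allyl double bond outrun closure of the eight-membered ring onto the hindered 1,1-disubstituted olefin. The fallback sets out from 6 and comes back at 9, so that steps 4 and 5 are not needed. Treatment of 6 with NaH and then vinyltriphenylphosphonium bromide in THF/DMF should add the C8 alkoxide to the vinylphosphonium salt to give the phosphorus ylide F7. Its intramolecular Wittig reaction with the C13 ketone closes the C13=C14 bond of the oxocene (Schweizer reaction).

3. Step 7. What may go wrong: poor facial selectivity if the conformational bias of the oxocene opposes the catalyst. The fallback sets out from 9 and comes back at 10. N-Bromosuccinimide in THF/H2O should place bromine on the face the substrate prefers and water on C13 from the other face, giving the (13S,14S)-bromohydrin F8. K2CO3 in MeOH then closes the oxirane with inversion at C14, so that oxygen ends on the face opposite to the one an electrophilic oxidant takes.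

**Further compounds**

F1 | step 3 | (6E)-nerolidol (racemic) | C=CC(C)(O)CC/C=C(\C)CCC=C(C)C
F2 | step 3 | nerolidyl acetoacetate | CC(=O)CC(=O)OC(C)(C=C)CC/C=C(\C)CCC=C(C)C
F3 | step 3 | (5E,9E)-farnesylacetone | CC(=O)CC/C=C(\C)CC/C=C(\C)CCC=C(C)C
F4 | step 3 | (5Z,9E)-farnesylacetone | CC(=O)CC/C=C(/C)CC/C=C(\C)CCC=C(C)C
F5 | step 3 | mirror-image enol ether (enantiomer of 5) | CC1(C)[C@@H](Br)CC[C@@]2(C)[C@H]1CC[C@@]1(C)OC(C)=CC[C@H]21
F6 | step 3 | mirror-image ketol (enantiomer of 6) | CC1(C)[C@@H](Br)CC[C@@]2(C)[C@H]1CC[C@@](C)(O)[C@@H]2CCC(C)=O
F7 | step 6 | phosphorus ylide from 6 (8-O-CH2-CH=PPh3) | CC1(C)[C@H](Br)CC[C@]2(C)[C@@H]1CC[C@](C)(OCC=P(c3ccccc3)(c3ccccc3)c3ccccc3)[C@H]2CCC(C)=O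
F8 | step 7 | (13S,14S)-14-bromo-13-hydroxy bromohydrin of 9 | CC1(C)[C@H](Br)CC[C@]2(C)[C@@H]1CC[C@]1(C)OC[C@H](Br)[C@@](C)(O)CC[C@@H]21
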